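Working atom numbers used throughout (decalin numbering): C1 carries the acetyl group, C2 the sec-butyl group, C3=C4 is the ring alkene, C4a and C8a are the ring-fusion carbons, C5 carries OH, C6 the ester oxygen, C7 is CH2, C8 carries CH3; Cα is the sec-butyl methine. In these numbers the target is 1S,2S,4aR,5S,6R,8R,8aS,αR.

## The problem

1. The target 21 is a trans-fused Δ3-octalin: cyclohexene ring A (C1–C2–C3=C4–C4a–C8a) fused through C4a–C8a to cyclohexane ring B (C4a–C5–C6–C7–C8–C8a).
2. Seven contiguous ring stereocentres must be set, plus the exocyclic (R)-sec-butyl carbon Cα. Cα differs only in Me versus Et, so it can neither steer nor be steered and has to be bought.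
3. H4a and H8a are trans-diaxial, and acetyl (C1) and sec-butyl (C2) are cis. In the ring-B chair O5 and the C8 methyl are equatorial and O6 is axial. The equatorial acetyl is peri to the equatorial C8 methyl, so C1 is an epimerisable centre and base must be avoided once it exists.
4. The C5/C6 diol is cis and only the axial, more hindered O6 is acylated. Ordinary acylation would favour the equatorial O5, and a 1,2-acyl shift is possible.
5. The acyl group is the half ester of (E)-3-methylglutaconic acid. Its CH2 is a vinylogous malonate position, so base, or acyl activation through a vinylketene, scrambles both the geometry and the position of the C=C bond.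
6. The feature that makes the key step possible is ring A: its single double bond C3=C4 is flanked by the stereocentres C2 and C4a, and the acetyl sits on C1. That is the retron of a Diels–Alder reaction between a diene C2=C3–C4=C4a and a dienophile C8a=C1. Because C4a and C8a are also joined by the four-carbon chain C5–C8, the cycloaddition can be intramolecular and closes ring B at the same time. The trans fusion and the cis acetyl/sec-butyl relation are those of the endo transition state of an all-E trienone, and equatorial O5 and C8-Me are what a chair-like tether prefers.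

## Retrosynthesis

21 ⇒ 20. Only two protecting-group bonds are cut: the O5–Si bond and the tert-butyl ester C–O bond. Both fall to acid in one operation; base is excluded by C1 and by the glutaconate. This fixes which two groups all earlier intermediates must carry.

20 ⇒ 19. The bonds C1–C2 and C4a–C8a are cut (intramolecular Diels–Alder). A cut in ring B alone (for example C5–C6) would leave a cyclohexene with four contiguous stereocentres still to be made. This cut removes both rings and four stereocentres (C1, C2, C4a, C8a) at once. Precursor 19 is acyclic, with four stereocentres (C5, C6, C8, Cα) and three E-alkenes. The forward reaction must be endo and must use the diene face on which O5 and C8-Me are equatorial.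

19 ⇒ 18 ⇒ 17 + 8. The alkenyl–carbinol bond C4a–C5 is cut. Cuts at C3–C4 (cross-coupling) or C2=C3 (olefination) would only join fragments. This cut also creates C5 under control of the neighbouring C6 acyloxy group and brings the whole diene and Cα in one fragment, the dienyl iodide 8. The forward reaction must be non-basic and aldehyde-selective, because 17 carries an enone, two esters and the acidic glutaconate CH2; a Ni/Cr coupling meets this. Aldehyde 17 has only two stereocentres and no diene.

17 ⇒ 16 ⇒ 15. The C5 aldehyde is taken back to a primary silyl ether, and the C8a=C1 bond is cut (cross-metathesis with methyl vinyl ketone) to the terminal vinyl group of 15. The enone must be installed before the diene: a vinyl group at C8a and the C4a=C4 bond would be 1,7-related and would close to a cyclohexene by ring-closing metathesis.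

15 ⇒ 14 + 4. The C6–O bond is cut, not the acyl C–O bond: carboxylate 4 displaces activated O6 of 14 with inversion. This needs no acyl activation, so the glutaconate cannot scramble. It is possible only while C6 is an unhindered acyclic carbinol. At this stage O5 (primary, silylated) and O6 (secondary, free) differ by substitution, so no protecting-group exchange on a ring diol is ever needed.

14 ⇒ 13 ⇒ 10 ⇒ 9. The C6–O bond comes from enamine-catalysed α-oxygenation of aldehyde 10 under catalyst control, since C8 is too remote to help. Aldehyde 10 comes from cleavage of the trisubstituted alkene of (R)-β-citronellene 9. Its seven remaining carbons are C5–C8, the C8 methyl, C8a and C1, with C8 already R. Diol 13 is differentiated by selective silylation to 14.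

4 ⇒ 3 ⇒ 2 ⇒ 1. The sp2–sp3 bond C3–C4 of the pentenedioate is cut (cross-coupling of a zinc enolate). The E geometry comes from the (E)-enol tosylate 2 of methyl acetoacetate 1. The methyl ester of 3 is removed by SN2 attack at methyl, not by hydroxide.

8 ⇒ 7 ⇒ 5. Two olefinations (C4=C4a, then C2=C3) lead back to (R)-2-methylbutan-1-ol 5, which supplies Cα.

## Roads not taken

Alternative 1: The most obvious order of cuts. The ester acyl–O6 bond is cut first, giving the diol A1 and the acid; A1 then comes from the Diels–Alder reaction of the acetonide-protected trienone A2. The forward key step is cyclisation of A2, acetonide removal, and regioselective acylation of A1. The chosen plan is better for three reasons. In A1 the equatorial O5–H is the more reactive hydroxyl and the wanted O6 is axial and 1,3-diaxial to H4a and H8, so O5 would need its own protection and removal. Acylating a hindered axial alcohol requires an activated acyl derivative of the glutaconate, which opens the vinylketene path to E/Z and positional scrambling. The SN2 alternative is closed on the ring, since it would need the C6 epimer and backside attack next to a substituted C5. The chosen plan makes the same C6–O bond by inversion on an acyclic carbinol and differentiates the two oxygens for free.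

Alternative 2: The cis-diol retron. Both C–O bonds are cut to the hexahydronaphthalene A3 (alkenes C3=C4 and C5=C6), which would come from the Diels–Alder reaction of the tetraene A4 carrying a (Z)-C5=C6 alkene in the tether. The forward key step is cyclisation of A4 followed by OsO4 dihydroxylation. This precursor carries only C8 and Cα. However, A3 has two cis-disubstituted ring alkenes of similar reactivity, and both faces of C5=C6 are flanked only by axial hydrogens, so neither chemo- nor facial selectivity is secured. The sp2 centres flatten the tether and the (Z)-triene can undergo a [1,5]-hydrogen shift. The diol would again arrive undifferentiated.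

Alternative 3: Union of two carbons of like polarity. The C5–C6 bond is cut to the keto-dialdehyde A5, to be closed by a SmI2 pinacol coupling to A1. The cyclohexene A5 would come from an intermolecular Diels–Alder reaction of the dienal acetal A6 with the enone A7. The chosen plan is better because both termini of A6 are alkyl-type, so the regiochemistry of the intermolecular cycloaddition has no bias. A7 is a sluggish β-branched enone whose C8 centre is too remote to control the face. The methyl ketone would have to be masked against SmI2. Which cis-diol the pinacol gives is uncertain, and the product is again an undifferentiated diol.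

Key step: step 14

Assumptions: (R)-2-methylbutan-1-ol, (R)-β-citronellene and (2-tert-butoxy-2-oxoethyl)zinc bromide solution are taken as purchasable. The sense of proline induction is taken as that known for linear aldehydes (L-proline gives the 2R aminooxy aldehyde), so D-proline is used for 2S.

## Steps

Step 1
Reactants: 1 methyl 3-oxobutanoate
Product: 2 methyl (2E)-3-{[(4-methylphenyl)sulfonyl]oxy}but-2-enoate
Conditions: TsCl, N-methylimidazole, Et3N, toluene, 0 °C
Reagents that add atoms: 4-methylbenzenesulfonyl chloride, Cc1ccc(cc1)S(Cl)(=O)=O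
Why: Stereoselective O-sulfonylation of a β-keto ester; with the amine/N-sulfonylimidazolium system the non-chelated enolate should give the (E)-enol tosylate, which fixes the side-chain alkene geometry.

Step 2
Reactants: 2 methyl (2E)-3-{[(4-methylphenyl)sulfonyl]oxy}but-2-enoate
Product: 3 5-tert-butyl 1-methyl (2E)-3-methylpent-2-enedioate
Conditions: BrZnCH2CO2tBu (1.3 equiv), Pd(OAc)2 (3 mol%), SPhos (6 mol%), THF, 50 °C
Reagents that add atoms: (2-tert-butoxy-2-oxoethyl)zinc bromide, CC(C)(C)OC(=O)C[Zn]Br
Why: Negishi cross-coupling of an enol tosylate with a Reformatsky-type zinc enolate; oxidative addition and reductive elimination retain configuration, so CH2CO2tBu should end trans to the methyl ester (E).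

Step 3
Reactants: 3 5-tert-butyl 1-methyl (2E)-3-methylpent-2-enedioate
Product: 4 (2E)-5-tert-butoxy-3-methyl-5-oxopent-2-enoic acid
Conditions: LiI (4 equiv), EtOAc, reflux, dark; dilute HCl work-up
Reagents that add atoms: none
Why: SN2 demethylation by iodide is neutral and cannot touch the tert-butyl ester; it avoids hydroxide, which would deprotonate the vinylogous malonate CH2 and scramble the alkene.

Step 4
Reactants: 5 (2R)-2-methylbutan-1-ol
Product: 7 (2E,4R)-4-methylhex-2-enal, via (2R)-2-methylbutanal 6 (not isolated)
Conditions: (COCl)2, DMSO, CH2Cl2, −78 °C; Et3N; then Ph3P=CHCHO, −78 °C → rt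
Reagents that add atoms: (triphenylphosphoranylidene)acetaldehyde, O=CC=P(c1ccccc1)(c1ccccc1)c1ccccc1
Why: One-pot Swern oxidation/Wittig olefination avoids isolating the volatile, configurationally labile α-branched aldehyde; the stabilised formyl ylide should give the (E)-enal, and Cα, bought with 5, is not touched.

Step 5
Reactants: 7 (2E,4R)-4-methylhex-2-enal
Product: 8 (1E,3E,5R)-1-iodo-5-methylhepta-1,3-diene
Conditions: CrCl2 (6 equiv), CHI3 (2 equiv), THF/dioxane 1:6, 0 °C → rt
Reagents that add atoms: iodoform, IC(I)I
Why: Takai iodo-olefination through a geminal dichromium species converts the aldehyde into the (E)-alkenyl iodide; the existing E-alkene and the γ-stereocentre are inert to Cr(II).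

Step 6
Reactants: 9 (3R)-3,7-dimethylocta-1,6-diene [(R)-β-citronellene]
Product: 10 (4R)-4-methylhex-5-enal
Conditions: O3 (1 equiv, dye end-point), CH2Cl2/MeOH, NaHCO3, −78 °C; Me2S, → rt
Reagents that add atoms: ozone, [O-][O+]=O
Why: Ozonolysis attacks the electron-rich trisubstituted alkene much faster than the monosubstituted vinyl group; the aldehyde maps atom for atom onto C5–C8 plus C8a=C1, with C8 already R.

Step 7
Reactants: 10 (4R)-4-methylhex-5-enal
Product: 13 (2S,4R)-4-methylhex-5-ene-1,2-diol, via aminooxy aldehyde 11 (not isolated), via aminooxy alcohol 12 (not isolated)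
Conditions: D-proline (20 mol%), PhNO (1.0 equiv), DMSO, rt; NaBH4, EtOH, 0 °C; crude, then Zn, AcOH/THF, rt
Reagents that add atoms: nitrosobenzene, O=Nc1ccccc1
Why: Proline-catalysed α-aminoxylation (enamine catalysis, O-selective nitroso aldol) sets C6 under catalyst control, D-proline giving the 2S epimer needed for the later inversion; borohydride reduction and reductive N–O cleavage then give the diol.

Step 8
Reactants: 13 (2S,4R)-4-methylhex-5-ene-1,2-diol
Product: 14 (2S,4R)-4-methyl-1-[(triethylsilyl)oxy]hex-5-en-2-ol
Conditions: TESCl (1.05 equiv), imidazole, CH2Cl2, −40 °C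
Reagents that add atoms: chlorotriethylsilane, CC[Si](Cl)(CC)CC
Why: Kinetic silylation distinguishes the primary from the secondary hydroxyl; this single step differentiates O5 from O6 for the whole synthesis.

Step 9
Reactants: 14 (2S,4R)-4-methyl-1-[(triethylsilyl)oxy]hex-5-en-2-ol; 4 (2E)-5-tert-butoxy-3-methyl-5-oxopent-2-enoic acid
Product: 15 5-tert-butyl 1-{(2R,4R)-4-methyl-1-[(triethylsilyl)oxy]hex-5-en-2-yl} (2E)-3-methylpent-2-enedioate
Conditions: PPh3, DIAD, toluene, 0 °C → rt
Reagents that add atoms: none
Why: Mitsunobu esterification: the carboxylate displaces the oxyphosphonium group by SN2 and inverts C6 from S to R; no acyl activation is involved, so the E-alkene of the acid cannot scramble through a vinylketene.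

Step 10
Reactants: 15 5-tert-butyl 1-{(2R,4R)-4-methyl-1-[(triethylsilyl)oxy]hex-5-en-2-yl} (2E)-3-methylpent-2-enedioate
Product: 16 5-tert-butyl 1-{(2R,4R,5E)-4-methyl-7-oxo-1-[(triethylsilyl)oxy]oct-5-en-2-yl} (2E)-3-methylpent-2-enedioate
Conditions: methyl vinyl ketone (5 equiv), second-generation Ru catalyst with chelating 2-isopropoxybenzylidene (5 mol%), CH2Cl2, 40 °C
Reagents that add atoms: but-3-en-2-one, C=CC(C)=O
Why: Olefin cross-metathesis of a terminal alkene with an electron-poor partner should give the (E)-enone; the trisubstituted enoate is inert, and the step is placed before any diene exists so that ring-closing metathesis is impossible.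

Step 11
Reactants: 16 5-tert-butyl 1-{(2R,4R,5E)-4-methyl-7-oxo-1-[(triethylsilyl)oxy]oct-5-en-2-yl} (2E)-3-methylpent-2-enedioate
Product: 17 5-tert-butyl 1-[(2R,4R,5E)-4-methyl-1,7-dioxooct-5-en-2-yl] (2E)-3-methylpent-2-enedioate
Conditions: (COCl)2, DMSO, CH2Cl2, −78 → −35 °C; iPr2NEt, −78 → −20 °C; cold pH 7 quench; used crude
Reagents that add atoms: none
Why: Direct Swern oxidation of a primary triethylsilyl ether: the chlorosulfonium salt cleaves the primary O–Si bond and the alkoxysulfonium collapses to the aldehyde, so no free 1-hydroxy-2-acyloxy compound (acyl migration) is formed.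

Step 12
Reactants: 17 5-tert-butyl 1-[(2R,4R,5E)-4-methyl-1,7-dioxooct-5-en-2-yl] (2E)-3-methylpent-2-enedioate; 8 (1E,3E,5R)-1-iodo-5-methylhepta-1,3-diene
Product: 18 5-tert-butyl 1-[(3E,5R,7R,8S,9E,11E,13R)-8-hydroxy-5,13-dimethyl-2-oxopentadeca-3,9,11-trien-7-yl] (2E)-3-methylpent-2-enedioate
Conditions: CrCl2 (5 equiv), NiCl2 (2 mol%), degassed DMSO, rt; aqueous work-up; used at once
Reagents that add atoms: none
Why: Nozaki–Hiyama–Kishi coupling: the alkenylchromium(III) species is non-basic and adds only to the aldehyde, with retention of the (E,E)-diene, leaving enone, esters and the acidic CH2 untouched. Polar Felkin–Anh attack anti to the α-acyloxy group should set C5 as S, anti to O6.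

Step 13
Reactants: 18 5-tert-butyl 1-[(3E,5R,7R,8S,9E,11E,13R)-8-hydroxy-5,13-dimethyl-2-oxopentadeca-3,9,11-trien-7-yl] (2E)-3-methylpent-2-enedioate
Product: 19 5-tert-butyl 1-{(3E,5R,7R,8S,9E,11E,13R)-5,13-dimethyl-2-oxo-8-[(triethylsilyl)oxy]pentadeca-3,9,11-trien-7-yl} (2E)-3-methylpent-2-enedioate
Conditions: TESCl, imidazole, DMF, 0 °C
Reagents that add atoms: chlorotriethylsilane, CC[Si](Cl)(CC)CC
Why: Silylation of the secondary alcohol under weakly basic conditions; it blocks oxa-Michael addition of O5 to the Lewis-acid-activated enone and enlarges the C5 substituent that steers the cycloaddition.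

Step 14
Reactants: 19 5-tert-butyl 1-{(3E,5R,7R,8S,9E,11E,13R)-5,13-dimethyl-2-oxo-8-[(triethylsilyl)oxy]pentadeca-3,9,11-trien-7-yl} (2E)-3-methylpent-2-enedioate
Product: 20 5-tert-butyl 1-{(1S,2R,4R,4aS,5S,6S,8aR)-5-acetyl-6-[(2R)-butan-2-yl]-4-methyl-1-[(triethylsilyl)oxy]-1,2,3,4,4a,5,6,8a-octahydronaphthalen-2-yl} (2E)-3-methylpent-2-enedioate
Conditions: Me2AlCl (2.5 equiv), CH2Cl2 (0.01 M), −78 → −30 °C; Rochelle salt work-up
Reagents that add atoms: none
Why: Concerted, asynchronous [4+2] cycloaddition of the (E,E)-diene C2=C3–C4=C4a to the (E)-enone C8a=C1, whose LUMO is lowered by aluminium on the acetyl oxygen. The closest known reaction type is the Lewis-acid-promoted intramolecular Diels–Alder reaction of (E,E,E)-1,7,9-decatrienes with a terminal carbonyl activator, which gives trans-fused octalins. Ring B (C4a–C5–C6–C7–C8–C8a) closes through the C4a–C8a bond with the four-carbon tether in a chair; ring A (C1–C2–C3=C4–C4a–C8a) is the cycloaddition ring itself, completed by the C1–C2 bond. The trans relation of H4a and H8a and the configuration at C1 follow from the E-enone reacting in the endo mode (acetyl under the diene). C2 follows from the suprafacial addition to the E,E-diene, which places H2 cis to H4a and the sec-butyl group cis to the acetyl group. The diene face is chosen by the tether: in the reacting chair O5–Si and the C8 methyl are both equatorial, avoiding allylic strain with C4–H and C1–H, and only the C6 acyloxy group is axial, whereas attack on the other face would put two groups axial. The step needs endo over exo selectivity, secured by the Lewis acid and the E geometry, and chemoselectivity for the enone, secured because the glutaconate alkene is trisubstituted, ester-tethered and not activated.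

Step 15
Reactants: 20 5-tert-butyl 1-{(1S,2R,4R,4aS,5S,6S,8aR)-5-acetyl-6-[(2R)-butan-2-yl]-4-methyl-1-[(triethylsilyl)oxy]-1,2,3,4,4a,5,6,8a-octahydronaphthalen-2-yl} (2E)-3-methylpent-2-enedioate
Product: 21 (3E)-5-{[(1S,2R,4R,4aS,5S,6S,8aR)-5-acetyl-6-[(2R)-butan-2-yl]-1-hydroxy-4-methyl-1,2,3,4,4a,5,6,8a-octahydronaphthalen-2-yl]oxy}-3-methyl-5-oxopent-3-enoic acid
Conditions: TFA/CH2Cl2/H2O 20:78:2, 0 °C → rt; evaporation, neutral silica
Reagents that add atoms: none
Why: Acidolysis removes the tert-butyl ester (loss of isobutene) and the silyl ether in one operation; no base is used, so C1, the position of the acyl group and the glutaconate geometry should be preserved.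

## Compound list

1 | methyl 3-oxobutanoate | COC(=O)CC(C)=O | starting material
2 | methyl (2E)-3-{[(4-methylphenyl)sulfonyl]oxy}but-2-enoate | COC(=O)/C=C(\C)OS(=O)(=O)c1ccc(C)cc1 | intermediate
3 | 5-tert-butyl 1-methyl (2E)-3-methylpent-2-enedioate | COC(=O)/C=C(\C)CC(=O)OC(C)(C)C | intermediate
4 | (2E)-5-tert-butoxy-3-methyl-5-oxopent-2-enoic acid | OC(=O)/C=C(\C)CC(=O)OC(C)(C)C | intermediate
5 | (2R)-2-methylbutan-1-ol | CC[C@@H](C)CO | starting material
6 | (2R)-2-methylbutanal | CC[C@@H](C)C=O | intermediate (not isolated)
7 | (2E,4R)-4-methylhex-2-enal | CC[C@@H](C)/C=C/C=O | intermediate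
8 | (1E,3E,5R)-1-iodo-5-methylhepta-1,3-diene | CC[C@@H](C)/C=C/C=C/I | intermediate
9 | (3R)-3,7-dimethylocta-1,6-diene | C=C[C@H](C)CCC=C(C)C | starting material
10 | (4R)-4-methylhex-5-enal | C=C[C@H](C)CCC=O | intermediate
11 | (2S,4R)-2-(anilinooxy)-4-methylhex-5-enal | C=C[C@H](C)C[C@H](ONc1ccccc1)C=O | intermediate (not isolated)
12 | (2S,4R)-2-(anilinooxy)-4-methylhex-5-en-1-ol | C=C[C@H](C)C[C@H](ONc1ccccc1)CO | intermediate (not isolated)
13 | (2S,4R)-4-methylhex-5-ene-1,2-diol | C=C[C@H](C)C[C@H](O)CO | intermediate
14 | (2S,4R)-4-methyl-1-[(triethylsilyl)oxy]hex-5-en-2-ol | C=C[C@H](C)C[C@H](O)CO[Si](CC)(CC)CC | intermediate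
15 | 5-tert-butyl 1-{(2R,4R)-4-methyl-1-[(triethylsilyl)oxy]hex-5-en-2-yl} (2E)-3-methylpent-2-enedioate | C=C[C@H](C)C[C@@H](OC(=O)/C=C(\C)CC(=O)OC(C)(C)C)CO[Si](CC)(CC)CC | intermediate
16 | 5-tert-butyl 1-{(2R,4R,5E)-4-methyl-7-oxo-1-[(triethylsilyl)oxy]oct-5-en-2-yl} (2E)-3-methylpent-2-enedioate | CC(=O)/C=C/[C@H](C)C[C@@H](OC(=O)/C=C(\C)CC(=O)OC(C)(C)C)CO[Si](CC)(CC)CC | intermediate
17 | 5-tert-butyl 1-[(2R,4R,5E)-4-methyl-1,7-dioxooct-5-en-2-yl] (2E)-3-methylpent-2-enedioate | CC(=O)/C=C/[C@H](C)C[C@@H](OC(=O)/C=C(\C)CC(=O)OC(C)(C)C)C=O | intermediate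
18 | 5-tert-butyl 1-[(3E,5R,7R,8S,9E,11E,13R)-8-hydroxy-5,13-dimethyl-2-oxopentadeca-3,9,11-trien-7-yl] (2E)-3-methylpent-2-enedioate | CC[C@@H](C)/C=C/C=C/[C@H](O)[C@H](OC(=O)/C=C(\C)CC(=O)OC(C)(C)C)C[C@@H](C)/C=C/C(C)=O | intermediate
19 | 5-tert-butyl 1-{(3E,5R,7R,8S,9E,11E,13R)-5,13-dimethyl-2-oxo-8-[(triethylsilyl)oxy]pentadeca-3,9,11-trien-7-yl} (2E)-3-methylpent-2-enedioate | CC[C@@H](C)/C=C/C=C/[C@H](O[Si](CC)(CC)CC)[C@H](OC(=O)/C=C(\C)CC(=O)OC(C)(C)C)C[C@@H](C)/C=C/C(C)=O | intermediate
20 | 5-tert-butyl 1-{(1S,2R,4R,4aS,5S,6S,8aR)-5-acetyl-6-[(2R)-butan-2-yl]-4-methyl-1-[(triethylsilyl)oxy]-1,2,3,4,4a,5,6,8a-octahydronaphthalen-2-yl} (2E)-3-methylpent-2-enedioate | CC[C@@H](C)[C@H]1C=C[C@H]2[C@H](O[Si](CC)(CC)CC)[C@H](OC(=O)/C=C(\C)CC(=O)OC(C)(C)C)C[C@@H](C)[C@@H]2[C@H]1C(C)=O | intermediate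
21 | (3E)-5-{[(1S,2R,4R,4aS,5S,6S,8aR)-5-acetyl-6-[(2R)-butan-2-yl]-1-hydroxy-4-methyl-1,2,3,4,4a,5,6,8a-octahydronaphthalen-2-yl]oxy}-3-methyl-5-oxopent-3-enoic acid | CC[C@@H](C)[C@H]1C=C[C@H]2[C@H](O)[C@H](OC(=O)/C=C(\C)CC(=O)O)C[C@@H](C)[C@@H]2[C@H]1C(C)=O | target

## Step count and least certain steps

Total step count: 15 (steps 1–3 to acid 4, steps 4–5 to iodide 8, steps 6–15 on the main line). Longest linear sequence: 10 steps (9 → 21, steps 6–15).

Step 14 (key step). The most likely failures are erosion of endo selectivity, or Lewis-acid ionisation of the dienylic C5–O–Si bond or of the tert-butyl ester before cycloaddition. The fallback drops both the Lewis acid and the silyl ether. It sets out from 18, which is heated in dilute toluene with a radical inhibitor at 80–100 °C, so that the free carbinol cyclises thermally to the hydroxy octalin tert-butyl ester F1. Acidolysis of F1 as in step 15 comes back to the route at 21. This costs some endo selectivity but removes every acid-labile interaction from the cyclisation.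

Step 12. The most likely failures are poor facial selectivity at C5, since substrate control by an α-acyloxy group is the least documented element of the route, or transfer of the acyl group from O6 to the chromium alkoxide at O5. The fallback replaces substrate control by reagent control. It sets out from 17 and 8 and uses the catalytic asymmetric Ni/Cr coupling (chromium with a chiral sulfonamide ligand, manganese as reductant, zirconocene dichloride as alkoxide scavenger), which releases the product from chromium as it forms. It comes back to the route at 18 and makes no new compound.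

Step 11. The most likely failures are epimerisation at C6 of the α-acyloxy aldehyde by the amine base, or amine-induced isomerisation of the glutaconate. The fallback is a base-free two-stage route. It sets out from 16: selective methanolysis of the primary silyl ether (PPTS, MeOH, 0 °C) gives the primary alcohol F2, which is oxidised at once with Dess–Martin periodinane without buffer amine. It comes back to the route at 17.

Step 9. The most likely failures are elimination, or incomplete inversion if the oxyphosphonium intermediate is intercepted slowly by this weakly acidic enoic acid. The fallback separates activation from displacement. It sets out from 14, which is converted to the methanesulfonate F3 (MsCl, Et3N, −20 °C). F3 is displaced by the caesium salt of 4 (18-crown-6, toluene/DMF, 50 °C) with inversion. It comes back to the route at 15.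

Step 2. The most likely failure is loss of geometric purity if the zinc enolate deprotonates the acidic product 3 and the dienolate reprotonates unselectively. The fallback takes the geometry from a purchased acid instead of building it. It sets out from commercial (2E)-3-methylpent-2-enedioic acid F4, which is treated with one equivalent of tert-butyl 2,2,2-trichloroacetimidate without added acid; the stronger, non-conjugated carboxyl protonates the imidate and should be esterified preferentially. It comes back to the route at 4.

## Further compounds

F1 | step 14 | 5-tert-butyl 1-{(1S,2R,4R,4aS,5S,6S,8aR)-5-acetyl-6-[(2R)-butan-2-yl]-1-hydroxy-4-methyl-1,2,3,4,4a,5,6,8a-octahydronaphthalen-2-yl} (2E)-3-methylpent-2-enedioate | CC[C@@H](C)[C@H]1C=C[C@H]2[C@H](O)[C@H](OC(=O)/C=C(\C)CC(=O)OC(C)(C)C)C[C@@H](C)[C@@H]2[C@H]1C(C)=O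
F0 | step 12 | none | none
F2 | step 11 | 5-tert-butyl 1-[(2R,4R,5E)-1-hydroxy-4-methyl-7-oxooct-5-en-2-yl] (2E)-3-methylpent-2-enedioate | CC(=O)/C=C/[C@H](C)C[C@@H](OC(=O)/C=C(\C)CC(=O)OC(C)(C)C)CO
F3 | step 9 | (2S,4R)-4-methyl-1-[(triethylsilyl)oxy]hex-5-en-2-yl methanesulfonate | C=C[C@H](C)C[C@H](OS(C)(=O)=O)CO[Si](CC)(CC)CC
F4 | step 2 | (2E)-3-methylpent-2-enedioic acid | OC(=O)/C=C(\C)CC(=O)O
A1 | alternative 1 | 1-[(1S,2S,4aR,5S,6R,8R,8aS)-2-[(2R)-butan-2-yl]-5,6-dihydroxy-8-methyl-1,2,4a,5,6,7,8,8a-octahydronaphthalen-1-yl]ethan-1-one | CC[C@@H](C)[C@H]1C=C[C@H]2[C@H](O)[C@H](O)C[C@@H](C)[C@@H]2[C@H]1C(C)=O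
A2 | alternative 1 | (3E,5R)-6-{(4R,5S)-2,2-dimethyl-5-[(1E,3E,5R)-5-methylhepta-1,3-dien-1-yl]-1,3-dioxolan-4-yl}-5-methylhex-3-en-2-one | CC[C@@H](C)/C=C/C=C/[C@@H]1OC(C)(C)O[C@@H]1C[C@@H](C)/C=C/C(C)=O
A3 | alternative 2 | 1-{2-[(2R)-butan-2-yl]-8-methyl-1,2,4a,7,8,8a-hexahydronaphthalen-1-yl}ethan-1-one, ring centres as in the target | CC[C@@H](C)[C@H]1C=C[C@H]2C=CC[C@@H](C)[C@@H]2[C@H]1C(C)=O
A4 | alternative 2 | (3E,5R,7Z,9E,11E,13R)-5,13-dimethylpentadeca-3,7,9,11-tetraen-2-one | CC[C@@H](C)/C=C/C=C/C=C\C[C@@H](C)/C=C/C(C)=O
A5 | alternative 3 | (2R)-2-{6-acetyl-5-[(2R)-butan-2-yl]-2-formylcyclohex-3-en-1-yl}-substituted butanal [3-(ring)butanal], ring centres as in the target | CC[C@@H](C)[C@H]1C=C[C@@H](C=O)[C@H]([C@H](C)CC=O)[C@H]1C(C)=O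
A6 | alternative 3 | (2E,4E,6R)-1,1-dimethoxy-6-methylocta-2,4-diene | CC[C@@H](C)/C=C/C=C/C(OC)OC
A7 | alternative 3 | (3E,5R)-7,7-dimethoxy-5-methylhept-3-en-2-one | CC(=O)/C=C/[C@H](C)CC(OC)OC
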